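**Retrosynthetic overview**

- The route rests on one feature of the 2H-chromene: the ether oxygen O1 sits on C8a and the alkene carbon C4 on C4a, two adjacent carbons of the benzene ring. The pyran ring is therefore cut at O1–C8a and C4–C4a into a C4a≡C8a aryne and a C2–C3–C4 tertiary-oxy ester that already holds the C2 stereocentre.
- The aryne carries a removable bromine at C5 that steers the oxygen to C8a; the C4 ketone formed is then reduced and dehydrated to the C3=C4 alkene.
- The side chain is cut at C5'–C6': Stille coupling of an allylic bromide (from SeO2 oxidation of the E-methyl group, C5') with an (E)-alkenylstannane.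
- Both stereocentres (C2 and C8', each S) come from C3 of one Sharpless epoxide of geraniol: hydride opening and oxidation give the hydroxy ester, the epoxy chloride gives (S)-dehydrolinalool.
- Ring order: the benzene ring is bought (4-methoxy-2-methylphenol); the pyran ring is the only ring formed, in the aryne step.

Key step: step 14

Remark: locants follow 2H-chromene numbering with the side chain C1'–C12' counted from C2; from step 16 on, all operations are kept below about 50 °C and shielded from light, on the assumption that oxa-6π ring opening of the 2H-chromene could otherwise erode C2.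

**Route**

Step 1
Reactants: 1 4-methoxy-2-methylphenol
Product: 2 4-methoxy-2-methylphenyl N,N-diethylcarbamate
Conditions: ClC(O)NEt2, K2CO3, MeCN, reflux
Reagents that add atoms: N,N-diethylcarbamoyl chloride, CCN(CC)C(=O)Cl
Why: O-carbamoylation of the phenoxide (acyl substitution) should be clean and gives a group that damps the phenol oxygen as a ring activator and later directs metalation.

Step 2
Reactants: 2 4-methoxy-2-methylphenyl N,N-diethylcarbamate
Product: 3 5-bromo-4-methoxy-2-methylphenyl N,N-diethylcarbamate
Conditions: NBS, MeCN, 0 °C → rt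
Reagents that add atoms: N-bromosuccinimide, O=C1CCC(=O)N1Br
Why: Electrophilic aromatic bromination is steered by the methoxy group, the strongest donor left, to its ortho positions, of which C5 (para to the methyl, one neighbour only) should be favoured over C3 (wedged between methyl and methoxy).

Step 3
Reactants: 3 5-bromo-4-methoxy-2-methylphenyl N,N-diethylcarbamate
Product: 5 3-bromo-4-methoxy-6-methyl-2-(trimethylsilyl)phenyl N,N-diethylcarbamate, via aryllithium 4 (not isolated)
Conditions: LiN(i-Pr)2 (1.3 equiv) added to 3 and Me3SiCl (3 equiv), THF, −78 °C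
Reagents that add atoms: chlorotrimethylsilane, C[Si](C)(C)Cl
Why: Directed ortho-metalation with in situ silyl trapping: the only hydrogen ortho to the carbamate is further acidified by the adjacent bromine, a lithium amide cannot undergo Br–Li exchange, and Me3SiCl present from the start should trap aryllithium 4 before LiBr loss or carbamoyl migration.

Step 4
Reactants: 5 3-bromo-4-methoxy-6-methyl-2-(trimethylsilyl)phenyl N,N-diethylcarbamate
Product: 6 3-bromo-4-methoxy-6-methyl-2-(trimethylsilyl)phenol
Conditions: Cp2Zr(H)Cl (3 equiv), THF, rt; aq. NH4Cl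
Reagents that add atoms: none
Why: Reductive carbamate cleavage by hydrozirconation of the carbonyl and collapse of the adduct releases the phenoxide at room temperature, conditions under which the aryl bromide and the aryl–silicon bond should be untouched.

Step 5
Reactants: 6 3-bromo-4-methoxy-6-methyl-2-(trimethylsilyl)phenol
Product: 7 3-bromo-4-methoxy-6-methyl-2-(trimethylsilyl)phenyl trifluoromethanesulfonate
Conditions: Tf2O, pyridine, CH2Cl2, 0 °C
Reagents that add atoms: trifluoromethanesulfonic anhydride, FC(F)(F)S(=O)(=O)OS(=O)(=O)C(F)(F)F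
Why: O-sulfonylation of the phenol with triflic anhydride is standard even for 2,6-disubstituted phenols and completes the o-silylaryl triflate.

Step 6
Reactants: 8 geraniol
Product: 9 (2S,3S)-2,3-epoxygeraniol, [(2S,3S)-3-methyl-3-(4-methylpent-3-en-1-yl)oxiran-2-yl]methanol
Conditions: Ti(O-i-Pr)4 (5 mol %), L-(+)-diethyl tartrate (7 mol %), t-BuOOH, 4 Å molecular sieves, CH2Cl2, −20 °C
Reagents that add atoms: tert-butyl hydroperoxide, CC(C)(C)OO
Why: Sharpless asymmetric epoxidation of the allylic alcohol; the L-(+)-tartrate–titanium complex delivers oxygen to the face that gives the (2S,3S)-epoxide, and C3 of this epoxide is the source of both C2 and C8' of the target.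

Step 7
Reactants: 9 (2S,3S)-2,3-epoxygeraniol
Product: 10 (S)-3,7-dimethyloct-6-ene-1,3-diol
Conditions: NaAlH2(OCH2CH2OMe)2, THF, 0 °C → rt
Reagents that add atoms: none
Why: Hydroxyl-directed hydride opening of the 2,3-epoxy alcohol: the alkoxyaluminate delivers hydride intramolecularly to C2, the C3–O bond is not touched, so the tertiary carbinol keeps its configuration (S).

Step 8
Reactants: 10 (S)-3,7-dimethyloct-6-ene-1,3-diol
Product: 11 (S)-3-hydroxy-3,7-dimethyloct-6-enoic acid
Conditions: TEMPO (cat.), PhI(OAc)2, MeCN/H2O, rt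
Reagents that add atoms: water, O
Why: Nitroxyl-catalysed oxidation takes the primary alcohol through the aldehyde hydrate to the acid, while the tertiary alcohol cannot be oxidised and the trisubstituted alkene is tolerated.

Step 9
Reactants: 11 (S)-3-hydroxy-3,7-dimethyloct-6-enoic acid
Product: 12 methyl (S)-3-hydroxy-3,7-dimethyloct-6-enoate
Conditions: MeI, KHCO3, DMF, rt
Reagents that add atoms: iodomethane, CI
Why: SN2 O-alkylation of the carboxylate under weakly basic conditions esterifies without touching the tertiary alcohol.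

Step 10
Reactants: 12 methyl (S)-3-hydroxy-3,7-dimethyloct-6-enoate
Product: 13 methyl (S)-3,7-dimethyl-3-(trimethylsilyloxy)oct-6-enoate
Conditions: Me3SiCl, imidazole, DMF, rt
Reagents that add atoms: chlorotrimethylsilane, C[Si](C)(C)Cl
Why: O-silylation of the tertiary alcohol with the small trimethylsilyl group masks the hydroxyl proton, so that fluoride can later release a proton-free alkoxide.

Step 11
Reactants: 9 (2S,3S)-2,3-epoxygeraniol
Product: 14 (2S,3R)-3-(chloromethyl)-2-methyl-2-(4-methylpent-3-en-1-yl)oxirane
Conditions: PPh3, CCl4, NaHCO3, reflux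
Reagents that add atoms: tetrachloromethane, ClC(Cl)(Cl)Cl
Why: Appel-type chlorination replaces the primary hydroxyl by SN2 at C1 and leaves the epoxide and both stereocentres as they are (the descriptor at the CH carbon changes only because chlorine raises the rank of C1).

Step 12
Reactants: 14 (2S,3R)-3-(chloromethyl)-2-methyl-2-(4-methylpent-3-en-1-yl)oxirane
Product: 15 (S)-3,7-dimethyloct-6-en-1-yn-3-ol, (S)-dehydrolinalool
Conditions: n-BuLi (3.2 equiv), THF, −78 → −30 °C; aq. NH4Cl
Reagents that add atoms: none
Why: Base-induced double elimination of a 2,3-epoxy chloride: deprotonation alpha to chlorine opens the epoxide to a chloroalkenyl alkoxide, dehydrochlorination then gives the alkyne, and as the C3–O bond stays intact the tertiary carbinol is obtained with retention (S).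

Step 13
Reactants: 15 (S)-3,7-dimethyloct-6-en-1-yn-3-ol
Product: 16 (S,E)-3,7-dimethyl-1-(tributylstannyl)octa-1,6-dien-3-ol
Conditions: Bu3SnH, PdCl2(PPh3)2 (2 mol %), THF, 0 °C → rt
Reagents that add atoms: tributylstannane, CCCC[SnH](CCCC)CCCC
Why: Palladium-catalysed syn-hydrostannation of the terminal alkyne places tin on the terminal carbon, away from the bulky tertiary carbinol, and so gives the (E)-alkenylstannane.

Step 14
Reactants: 7 3-bromo-4-methoxy-6-methyl-2-(trimethylsilyl)phenyl trifluoromethanesulfonate and 13 methyl (S)-3,7-dimethyl-3-(trimethylsilyloxy)oct-6-enoate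
Product: 20 (S)-5-bromo-6-methoxy-2,8-dimethyl-2-(4-methylpent-3-en-1-yl)chroman-4-one, via bromoaryne 17 (not isolated), via cesium alkoxide 18 (not isolated), via aryl cesium adduct 19 (not isolated)
Conditions: CsF (5 equiv), 18-crown-6 (cat.), THF, 0 °C → rt; 7 (2 equiv)
Reagents that add atoms: none
Why: Proposed new method: fluoride removes the silyl group of 7 and triflate departs to give bromoaryne 17, while the same fluoride unmasks silyl ether 13 to the proton-free cesium alkoxide 18; its oxygen adds to C8a and the C4a aryl anion 19 attacks the ester carbonyl, expelling methoxide and forming O1–C8a and C4–C4a in one operation. The closest known reactions are the fluoride-triggered annulation of arynes with salicylate esters to xanthones and the addition of tert-alkoxides to arynes; what is new is an aliphatic tertiary alkoxide carrying a beta-ester as the partner. The pyranone ring closes by 6-exo-trig acyl substitution. No stereocentre is formed: C2 comes from 13 with retention because its C–O bond is never broken, which is also why a tertiary aryl ether that SN2 chemistry cannot give is accessible here. The step needs oxygen attack at C8a and not at C4a, and this is secured by the C5 bromine, whose inductive distortion of the aryne places the developing anion next to it, reinforced by the C6 methoxy group para to C8a and outweighing the flanking C8 methyl. The silyl ether is used in place of the free alcohol so that no O–H proton can quench 19 before acylation, and low temperature with an excess of 7 (which also consumes the methoxide set free) is meant to hold back retro-aldol cleavage of 18, bromide loss from 19 and base-induced retro-oxa-Michael opening of 20.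

Step 15
Reactants: 20 (S)-5-bromo-6-methoxy-2,8-dimethyl-2-(4-methylpent-3-en-1-yl)chroman-4-one
Product: 21 (2S)-5-bromo-6-methoxy-2,8-dimethyl-2-(4-methylpent-3-en-1-yl)chroman-4-ol (mixture of C4 epimers)
Conditions: NaBH4, CeCl3·7H2O, MeOH, −20 → 0 °C
Reagents that add atoms: none
Why: Hydride 1,2-reduction of the aryl ketone under Luche conditions is fast and nearly neutral, so enolisation at C3 and retro-oxa-Michael opening should not intervene; the C4 configuration is irrelevant because C4 becomes sp2 in the next step.

Step 16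
Reactants: 21 (2S)-5-bromo-6-methoxy-2,8-dimethyl-2-(4-methylpent-3-en-1-yl)chroman-4-ol
Product: 22 (S)-5-bromo-6-methoxy-2,8-dimethyl-2-(4-methylpent-3-en-1-yl)-2H-chromene
Conditions: methyl N-(triethylammoniosulfonyl)carbamate (Burgess reagent), toluene, 50 °C
Reagents that add atoms: none
Why: Dehydration with the Burgess reagent proceeds by syn-elimination of the sulfamate ester of the benzylic alcohol (a syn hydrogen is available on C3 in either C4 epimer) and avoids the protic acid that could let a benzylic cation engage the side-chain alkene.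

Step 17
Reactants: 22 (S)-5-bromo-6-methoxy-2,8-dimethyl-2-(4-methylpent-3-en-1-yl)-2H-chromene
Product: 24 (S)-6-methoxy-2,8-dimethyl-2-(4-methylpent-3-en-1-yl)-2H-chromene, via aryllithium 23 (not isolated)
Conditions: n-BuLi, THF, −78 °C; then MeOH
Reagents that add atoms: none
Why: Bromine–lithium exchange at −78 °C followed by protonation of aryllithium 23 removes the directing bromine; the chromene carries no acidic hydrogen and no electrophilic group.

Step 18
Reactants: 24 (S)-6-methoxy-2,8-dimethyl-2-(4-methylpent-3-en-1-yl)-2H-chromene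
Product: 25 (S)-2,8-dimethyl-2-(4-methylpent-3-en-1-yl)-2H-chromen-6-ol
Conditions: Ph2PLi (from Ph2PH and n-BuLi), THF, rt → 45 °C, dark; aq. NH4Cl
Reagents that add atoms: none
Why: Nucleophilic demethylation (SN2 at the methyl carbon by diphenylphosphide) cleaves the aryl methyl ether without acid and without strong heating, which suits the acid-sensitive and possibly heat-sensitive chromene.

Step 19
Reactants: 25 (S)-2,8-dimethyl-2-(4-methylpent-3-en-1-yl)-2H-chromen-6-ol
Product: 26 tert-butyl{[(S)-2,8-dimethyl-2-(4-methylpent-3-en-1-yl)-2H-chromen-6-yl]oxy}dimethylsilane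
Conditions: t-BuMe2SiCl, imidazole, DMF, rt
Reagents that add atoms: tert-butyldimethylsilyl chloride, CC(C)(C)[Si](C)(C)Cl
Why: O-silylation of the phenol gives an ether that should withstand the oxidation and coupling steps and is removed by fluoride at the end.

Step 20
Reactants: 26 tert-butyl{[(S)-2,8-dimethyl-2-(4-methylpent-3-en-1-yl)-2H-chromen-6-yl]oxy}dimethylsilane
Product: 27 (S,E)-5-[6-(tert-butyldimethylsilyloxy)-2,8-dimethyl-2H-chromen-2-yl]-2-methylpent-2-en-1-ol
Conditions: SeO2 (cat.), t-BuOOH, salicylic acid (cat.), CH2Cl2, 0 °C → rt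
Reagents that add atoms: selenium dioxide, O=[Se]=O; tert-butyl hydroperoxide, CC(C)(C)OO
Why: SeO2-catalysed allylic oxidation (ene reaction, then [2,3]-sigmatropic shift) hydroxylates the methyl group trans to the chain and gives the (E)-allylic alcohol, the C3=C4 alkene has no allylic hydrogen, and any enal formed can be returned to 27 with NaBH4.

Step 21
Reactants: 27 (S,E)-5-[6-(tert-butyldimethylsilyloxy)-2,8-dimethyl-2H-chromen-2-yl]-2-methylpent-2-en-1-ol
Product: 28 (S,E)-2-(5-bromo-4-methylpent-3-en-1-yl)-6-(tert-butyldimethylsilyloxy)-2,8-dimethyl-2H-chromene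
Conditions: CBr4, PPh3, CH2Cl2, 0 °C
Reagents that add atoms: tetrabromomethane, BrC(Br)(Br)Br
Why: Appel bromination converts the primary allylic alcohol into the bromide by SN2 under neutral conditions without allylic transposition.

Step 22
Reactants: 28 (S,E)-2-(5-bromo-4-methylpent-3-en-1-yl)-6-(tert-butyldimethylsilyloxy)-2,8-dimethyl-2H-chromene and 16 (S,E)-3,7-dimethyl-1-(tributylstannyl)octa-1,6-dien-3-ol
Product: 29 (S)-6-(tert-butyldimethylsilyloxy)-2-[(3E,6E,8S)-8-hydroxy-4,8,12-trimethyltrideca-3,6,11-trien-1-yl]-2,8-dimethyl-2H-chromene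
Conditions: Pd2(dba)3 (2.5 mol %), AsPh3 (20 mol %), THF, rt → 40 °C, dark
Reagents that add atoms: none
Why: Stille coupling of an allylic bromide with an alkenylstannane: oxidative addition gives an allylpalladium species, transmetalation and reductive elimination join C5' to C6' at the less hindered allyl terminus with retention of both alkene geometries, and the free tertiary alcohol is tolerated.

Step 23
Reactants: 29 (S)-6-(tert-butyldimethylsilyloxy)-2-[(3E,6E,8S)-8-hydroxy-4,8,12-trimethyltrideca-3,6,11-trien-1-yl]-2,8-dimethyl-2H-chromene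
Product: 30 (S)-2-[(3E,6E,8S)-8-hydroxy-4,8,12-trimethyltrideca-3,6,11-trien-1-yl]-2,8-dimethyl-2H-chromen-6-ol
Conditions: Bu4NF, THF, 0 °C; aq. NH4Cl
Reagents that add atoms: none
Why: Fluoride cleaves the aryl silyl ether at 0 °C (desilylation driven by Si–F bond formation) without affecting the tertiary allylic alcohol, the skipped diene or the chromene.

**Compound list**

1 | 4-methoxy-2-methylphenol | COc1ccc(O)c(C)c1 | starting material
2 | 4-methoxy-2-methylphenyl N,N-diethylcarbamate | CCN(CC)C(=O)Oc1ccc(OC)cc1C | intermediate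
3 | 5-bromo-4-methoxy-2-methylphenyl N,N-diethylcarbamate | CCN(CC)C(=O)Oc1cc(Br)c(OC)cc1C | intermediate
4 | 3-bromo-2-lithio-4-methoxy-6-methylphenyl N,N-diethylcarbamate (not isolated) | CCN(CC)C(=O)Oc1c(C)cc(OC)c(Br)c1[Li] | intermediate
5 | 3-bromo-4-methoxy-6-methyl-2-(trimethylsilyl)phenyl N,N-diethylcarbamate | CCN(CC)C(=O)Oc1c(C)cc(OC)c(Br)c1[Si](C)(C)C | intermediate
6 | 3-bromo-4-methoxy-6-methyl-2-(trimethylsilyl)phenol | Cc1cc(OC)c(Br)c([Si](C)(C)C)c1O | intermediate
7 | 3-bromo-4-methoxy-6-methyl-2-(trimethylsilyl)phenyl trifluoromethanesulfonate | Cc1cc(OC)c(Br)c([Si](C)(C)C)c1OS(=O)(=O)C(F)(F)F | intermediate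
8 | geraniol | CC(C)=CCC/C(C)=C/CO | starting material
9 | (2S,3S)-2,3-epoxygeraniol | CC(C)=CCC[C@]1(C)O[C@H]1CO | intermediate
10 | (S)-3,7-dimethyloct-6-ene-1,3-diol | CC(C)=CCC[C@](C)(O)CCO | intermediate
11 | (S)-3-hydroxy-3,7-dimethyloct-6-enoic acid | CC(C)=CCC[C@](C)(O)CC(=O)O | intermediate
12 | methyl (S)-3-hydroxy-3,7-dimethyloct-6-enoate | CC(C)=CCC[C@](C)(O)CC(=O)OC | intermediate
13 | methyl (S)-3,7-dimethyl-3-(trimethylsilyloxy)oct-6-enoate | CC(C)=CCC[C@](C)(O[Si](C)(C)C)CC(=O)OC | intermediate
14 | (2S,3R)-3-(chloromethyl)-2-methyl-2-(4-methylpent-3-en-1-yl)oxirane | CC(C)=CCC[C@]1(C)O[C@H]1CCl | intermediate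
15 | (S)-3,7-dimethyloct-6-en-1-yn-3-ol | CC(C)=CCC[C@](C)(O)C#C | intermediate
16 | (S,E)-3,7-dimethyl-1-(tributylstannyl)octa-1,6-dien-3-ol | CC(C)=CCC[C@](C)(O)/C=C/[Sn](CCCC)(CCCC)CCCC | intermediate
17 | 3-bromo-4-methoxy-6-methylbenzyne (not isolated) | CC1=CC(OC)=C(Br)C#C1 | intermediate
18 | cesium (S)-1-methoxy-3,7-dimethyl-1-oxooct-6-en-3-olate (not isolated) | [Cs+].CC(C)=CCC[C@](C)([O-])CC(=O)OC | intermediate
19 | aryl cesium adduct, methyl (S)-3-(3-bromo-2-cesio-4-methoxy-6-methylphenoxy)-3,7-dimethyloct-6-enoate (not isolated) | [Cs+].CC(C)=CCC[C@@](C)(CC(=O)OC)Oc1c(C)cc(OC)c(Br)[c-]1 | intermediate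
20 | (S)-5-bromo-6-methoxy-2,8-dimethyl-2-(4-methylpent-3-en-1-yl)chroman-4-one | CC(C)=CCC[C@@]1(C)CC(=O)c2c(Br)c(OC)cc(C)c2O1 | intermediate
21 | (2S)-5-bromo-6-methoxy-2,8-dimethyl-2-(4-methylpent-3-en-1-yl)chroman-4-ol, C4 epimers | CC(C)=CCC[C@@]1(C)CC(O)c2c(Br)c(OC)cc(C)c2O1 | intermediate
22 | (S)-5-bromo-6-methoxy-2,8-dimethyl-2-(4-methylpent-3-en-1-yl)-2H-chromene | CC(C)=CCC[C@@]1(C)C=Cc2c(Br)c(OC)cc(C)c2O1 | intermediate
23 | (S)-5-lithio-6-methoxy-2,8-dimethyl-2-(4-methylpent-3-en-1-yl)-2H-chromene (not isolated) | CC(C)=CCC[C@@]1(C)C=Cc2c([Li])c(OC)cc(C)c2O1 | intermediate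
24 | (S)-6-methoxy-2,8-dimethyl-2-(4-methylpent-3-en-1-yl)-2H-chromene | CC(C)=CCC[C@@]1(C)C=Cc2cc(OC)cc(C)c2O1 | intermediate
25 | (S)-2,8-dimethyl-2-(4-methylpent-3-en-1-yl)-2H-chromen-6-ol | CC(C)=CCC[C@@]1(C)C=Cc2cc(O)cc(C)c2O1 | intermediate
26 | tert-butyl{[(S)-2,8-dimethyl-2-(4-methylpent-3-en-1-yl)-2H-chromen-6-yl]oxy}dimethylsilane | CC(C)=CCC[C@@]1(C)C=Cc2cc(O[Si](C)(C)C(C)(C)C)cc(C)c2O1 | intermediate
27 | (S,E)-5-[6-(tert-butyldimethylsilyloxy)-2,8-dimethyl-2H-chromen-2-yl]-2-methylpent-2-en-1-ol | OC/C(C)=C/CC[C@@]1(C)C=Cc2cc(O[Si](C)(C)C(C)(C)C)cc(C)c2O1 | intermediate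
28 | (S,E)-2-(5-bromo-4-methylpent-3-en-1-yl)-6-(tert-butyldimethylsilyloxy)-2,8-dimethyl-2H-chromene | BrC/C(C)=C/CC[C@@]1(C)C=Cc2cc(O[Si](C)(C)C(C)(C)C)cc(C)c2O1 | intermediate
29 | (S)-6-(tert-butyldimethylsilyloxy)-2-[(3E,6E,8S)-8-hydroxy-4,8,12-trimethyltrideca-3,6,11-trien-1-yl]-2,8-dimethyl-2H-chromene | CC(C)=CCC[C@](C)(O)/C=C/C/C(C)=C/CC[C@@]1(C)C=Cc2cc(O[Si](C)(C)C(C)(C)C)cc(C)c2O1 | intermediate
30 | (S)-2-[(3E,6E,8S)-8-hydroxy-4,8,12-trimethyltrideca-3,6,11-trien-1-yl]-2,8-dimethyl-2H-chromen-6-ol | CC(C)=CCC[C@](C)(O)/C=C/C/C(C)=C/CC[C@@]1(C)C=Cc2cc(O)cc(C)c2O1 | target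

**Step count**

Total: 23 steps. Longest linear sequence: 15 steps (geraniol 8 through steps 6–10 and 14–23 to 30).

**Steps most likely to fail**

1. Step 14 (aryne annulation). The intermediates may be lost faster than the ring closes: retro-aldol cleavage of the unmasked alkoxide, loss of bromide from the ortho-bromoaryl anion, protonation in place of acylation, or racemisation of C2 through base-induced retro-oxa-Michael opening and reclosure.
Fallback (known chemistry), setting out from 15 and returning at 24: commercial 4-methoxy-2-methylaniline (Cc1cc(OC)ccc1N) would be iodinated ortho to nitrogen (ICl, AcOH) to 2-iodo-4-methoxy-6-methylaniline F1 and converted by Sandmeyer bromination (t-BuONO, CuBr2, MeCN) into 2-bromo-1-iodo-5-methoxy-3-methylbenzene F2. Sonogashira coupling of 15 at the iodide of F2 (PdCl2(PPh3)2, CuI, Et3N, rt) should give (S)-1-(2-bromo-5-methoxy-3-methylphenyl)-3,7-dimethyloct-6-en-1-yn-3-ol F3. Semihydrogenation (Pd/CaCO3 poisoned with Pb(OAc)2, quinoline, H2) should give (S,Z)-1-(2-bromo-5-methoxy-3-methylphenyl)-3,7-dimethylocta-1,6-dien-3-ol F4. Palladium-catalysed intramolecular aryl etherification of the tertiary alcohol (Pd(OAc)2, 2-(di-tert-butylphosphino)-1,1'-binaphthyl, Cs2CO3, toluene, 60 °C) would then close O1–C8a and give 24, with C2 retained because the carbinol C–O bond is untouched. The route resumes at step 18; steps 1–10 and 14–17 are then not needed.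

2. Step 3 (ortho-silylation next to bromine). Deprotonation may go astray: benzylic metalation of the ortho-methyl group with carbamoyl transfer, LiBr loss from the ortho-bromoaryllithium, or anionic carbamoyl migration before silyl capture.
Fallback, setting out from 3 and returning at 6: hydrolysis of the carbamate (KOH, EtOH, reflux) would give 5-bromo-4-methoxy-2-methylphenol F5. Iodination at the only free position ortho to the hydroxyl (I2, morpholine, CH2Cl2) would give 3-bromo-2-iodo-4-methoxy-6-methylphenol F6, and O-silylation ((Me3Si)2NH, THF, reflux) would give (3-bromo-2-iodo-4-methoxy-6-methylphenoxy)trimethylsilane F7. Treatment with n-BuLi (THF, −100 → −78 °C) should effect selective iodine–lithium exchange, and the aryllithium is captured intramolecularly by 1,3 O→C silyl migration (retro-Brook rearrangement) to give 6 after work-up. Step 4 is then omitted and the route continues with step 5.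

3. Step 22 (Stille coupling). The C3'=C4' geometry may erode through syn–anti isomerisation of the allylpalladium intermediate, coupling may occur at the wrong allyl terminus, or the stannane may be lost by protodestannylation.
Fallback, setting out from 28 and 15 and returning at 29: copper-mediated alkynylation of the allylic bromide (CuI, NaI, K2CO3, DMF, rt) would join C5' to the alkyne terminus of 15 and give the 6',7'-didehydro analogue of 29 (C6'≡C7' alkyne) F8. Hydroxyl-directed trans-hydroalumination of this propargylic alcohol (NaAlH2(OCH2CH2OMe)2, THF, 0 °C → rt; aqueous work-up) should give the (E)-alkene 29; should the aryl silyl ether be cleaved at this point, the product is 30 itself. Stannane 16 and step 13 are then not needed.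

**Further compounds**

F1 | step 14 | 2-iodo-4-methoxy-6-methylaniline | Cc1cc(OC)cc(I)c1N
F2 | step 14 | 2-bromo-1-iodo-5-methoxy-3-methylbenzene | Cc1cc(OC)cc(I)c1Br
F3 | step 14 | (S)-1-(2-bromo-5-methoxy-3-methylphenyl)-3,7-dimethyloct-6-en-1-yn-3-ol | CC(C)=CCC[C@](C)(O)C#Cc1cc(OC)cc(C)c1Br
F4 | step 14 | (S,Z)-1-(2-bromo-5-methoxy-3-methylphenyl)-3,7-dimethylocta-1,6-dien-3-ol | CC(C)=CCC[C@](C)(O)/C=C\c1cc(OC)cc(C)c1Br
F5 | step 3 | 5-bromo-4-methoxy-2-methylphenol | Cc1cc(OC)c(Br)cc1O
F6 | step 3 | 3-bromo-2-iodo-4-methoxy-6-methylphenol | Cc1cc(OC)c(Br)c(I)c1O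
F7 | step 3 | (3-bromo-2-iodo-4-methoxy-6-methylphenoxy)trimethylsilane | Cc1cc(OC)c(Br)c(I)c1O[Si](C)(C)C
F8 | step 22 | 6',7'-didehydro analogue of 29 (C6'≡C7' alkyne) | CC(C)=CCC[C@](C)(O)C#CC/C(C)=C/CC[C@@]1(C)C=Cc2cc(O[Si](C)(C)C(C)(C)C)cc(C)c2O1
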